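Retrosynthetic cuts: (i) the enone goes back to the (E)-tertiary allylic alcohol C2–CH2–CH=CH–C(OH)Me2 by oxidative 1,3-transposition. This mask keeps the base-labile β-aryloxy ketone, and with it C2, out of every basic step. (ii) The C7–CH2 and C8–CHO bonds of benzene ring A are cut together.
Enabling feature: CH2OC(O)C15H31 on C7 and CHO on C8 are neighbours and together are the ring-opened valence isomer of a 1-acyloxy-2-hydroxybenzocyclobutene. C8 lies beside C8a, which carries the pyran oxygen O1, so a C7≡C8 aryne is a 3-alkoxyaryne that takes a carbon nucleophile at C7 and puts the carbanion on C8.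
Both carbons and the whole palmitate therefore arrive in one operation from the enol silane of palmitoyloxyacetaldehyde and an 8-silyl-7-triflyloxychroman.
(iii) The aryne precursor goes back to the 7-hydroxychroman (C8 bromination, retro-Brook shift, triflation). (iv) O1–C2 and the side-chain CH2–CH= bond are cut to an o-(3-methylbut-3-enyl)phenol and methyl acrylate. (v) ArCH2–CH2 is cut to an o-quinone methide and a methallyl Grignard reagent.
Forward order: ring A is bought. Ring B (dihydropyran) closes in step 4 together with the side chain. A four-membered ring C is closed and reopened in step 11, where the ester chain is joined, and the enone is unveiled last.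
Stereochemistry: the single stereocentre C2 (S) is set by the chiral bis(oxazoline)–palladium catalyst in the oxypalladation of step 4, and none of its four bonds is touched afterwards.

Key step: step 11

Assumption: (S,S)-Bn-BOXAX, that is (Sa)-2,2'-bis[(4S)-4-benzyl-4,5-dihydrooxazol-2-yl]-1,1'-binaphthyl, is taken to give the (2S)-chroman by analogy with the closest 2-methylchroman-forming oxypalladations; if the sense of induction were opposite, the mirror-image ligand would be used.

Step 1
Reactants: 1 2,4-dihydroxy-6-methoxybenzaldehyde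
Product: 2 2,4-bis(tert-butoxycarbonyloxy)-6-methoxybenzaldehyde
Conditions: Boc2O (2.4 equiv), iPr2NEt, DMAP (cat.), THF, 0→23 °C
Reagents that add atoms: di-tert-butyl dicarbonate, CC(C)(C)OC(=O)OC(=O)OC(C)(C)C
Why: DMAP-catalysed O-acylation turns both phenols into tert-butyl carbonates, the ortho one serving later as the trigger for o-quinone methide formation and the para one as the protecting group of the future O7.

Step 2
Reactants: 2 2,4-bis(tert-butoxycarbonyloxy)-6-methoxybenzaldehyde
Product: 3 [2,4-bis(tert-butoxycarbonyloxy)-6-methoxyphenyl]methanol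
Conditions: BH3·THF, THF, 0 °C; H2O
Reagents that add atoms: none
Why: Borane reduction of the aldehyde runs through a neutral borate ester and not a free alkoxide, so the neighbouring carbonate should not migrate before it is wanted.

Step 3
Reactants: 3 [2,4-bis(tert-butoxycarbonyloxy)-6-methoxyphenyl]methanol; 4 2-methylallylmagnesium chloride, CH2=C(CH3)CH2MgCl
Product: 6 tert-butyl 3-hydroxy-5-methoxy-4-(3-methylbut-3-en-1-yl)phenyl carbonate, via o-quinone methide 5 (not isolated)
Conditions: 4 (2.3 equiv), Et2O–THF, −78→0 °C; aq NH4Cl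
Reagents that add atoms: none
Why: Anionic o-quinone methide generation (magnesium alkoxide, O-to-O carbonate transfer, loss of tert-butyl carbonate) is followed by 1,4-addition of the second equivalent of the Grignard reagent, which rearomatises ring A, while low temperature and a small excess should spare the para carbonate.

Step 4
Reactants: 6 tert-butyl 3-hydroxy-5-methoxy-4-(3-methylbut-3-en-1-yl)phenyl carbonate; 7 methyl acrylate
Product: 8 methyl (E)-4-[(2S)-7-(tert-butoxycarbonyloxy)-5-methoxy-2-methylchroman-2-yl]but-2-enoate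
Conditions: Pd(OCOCF3)2 (10 mol%), (S,S)-Bn-BOXAX (40 mol%), p-benzoquinone (4 equiv), 7 (5 equiv), CH2Cl2, 23 °C
Reagents that add atoms: none
Why: In this enantioselective domino Wacker–Heck reaction the 6-exo-trig oxypalladation of the 1,1-disubstituted alkene inside the chiral pocket of the divalent palladium–BOXAX complex sets C2, the neopentyl σ-alkylpalladium has no β-hydrogen and therefore inserts the acrylate, and β-hydride elimination gives the (E)-enoate while benzoquinone reoxidises zerovalent palladium.

Step 5
Reactants: 8 methyl (E)-4-[(2S)-7-(tert-butoxycarbonyloxy)-5-methoxy-2-methylchroman-2-yl]but-2-enoate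
Product: 9 (2S)-2-[(E)-4-hydroxy-4-methylpent-2-en-1-yl]-5-methoxy-2-methylchroman-7-ol
Conditions: MeMgBr (7 equiv), LaCl3·2LiCl (30 mol%), THF, −20→0 °C; aq NH4Cl
Reagents that add atoms: methylmagnesium bromide, C[Mg]Br
Why: Double 1,2-addition of the Grignard reagent to the enoate (the lanthanum salt holds back enolisation and 1,4-addition) gives the tertiary allylic alcohol that masks the enone, and the same reagent removes the aryl carbonate by acyl substitution.

Step 6
Reactants: 9 (2S)-2-[(E)-4-hydroxy-4-methylpent-2-en-1-yl]-5-methoxy-2-methylchroman-7-ol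
Product: 10 (2S)-8-bromo-2-[(E)-4-hydroxy-4-methylpent-2-en-1-yl]-5-methoxy-2-methylchroman-7-ol
Conditions: NBS (1.0 equiv), CH2Cl2, −78→−40 °C
Reagents that add atoms: N-bromosuccinimide, O=C1CCC(=O)N1Br
Why: Electrophilic aromatic bromination ortho to the free phenol should prefer C8 over C6, because C4H2 forces the methyl of the 5-methoxy group into the ring plane toward C6 whereas O1 is tied back in ring B (the bias that sends NBS to C8 of 5,7-dialkoxyflavans), and the phenol is far more reactive than the side-chain alkene.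

Step 7
Reactants: 10 (2S)-8-bromo-2-[(E)-4-hydroxy-4-methylpent-2-en-1-yl]-5-methoxy-2-methylchroman-7-ol
Product: 11 (2S)-8-bromo-5-methoxy-2-methyl-2-[(E)-4-methyl-4-(trimethylsilyloxy)pent-2-en-1-yl]-7-(trimethylsilyloxy)chroman
Conditions: HMDS, Me3SiCl (cat.), THF, 60 °C; evaporation
Reagents that add atoms: hexamethyldisilazane, C[Si](C)(C)N[Si](C)(C)C
Why: O-silylation of both hydroxyl groups with the disilazane gives only a volatile by-product, so the hydrolytically labile aryl silyl ether can be used after evaporation.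

Step 8
Reactants: 11 (2S)-8-bromo-5-methoxy-2-methyl-2-[(E)-4-methyl-4-(trimethylsilyloxy)pent-2-en-1-yl]-7-(trimethylsilyloxy)chroman
Product: 13 (2S)-5-methoxy-2-methyl-2-[(E)-4-methyl-4-(trimethylsilyloxy)pent-2-en-1-yl]-8-(trimethylsilyl)chroman-7-yl trifluoromethanesulfonate, via lithium phenolate 12 (not isolated)
Conditions: nBuLi (1.1 equiv), THF, −78 °C; then PhNTf2, −78→23 °C
Reagents that add atoms: N-phenylbis(trifluoromethanesulfonimide), O=S(=O)(N(c1ccccc1)S(=O)(=O)C(F)(F)F)C(F)(F)F
Why: Bromine–lithium exchange followed by the 1,3 O-to-C silyl shift (retro-Brook rearrangement) places silicon on C8 and frees the phenolate, which is triflated in the same flask, the standard entry to o-silylaryl triflates.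

Step 9
Reactants: 14 rac-1-monopalmitin (2,3-dihydroxypropyl hexadecanoate)
Product: 15 2-oxoethyl hexadecanoate
Conditions: NaIO4, THF–H2O, 23 °C
Reagents that add atoms: none
Why: Malaprade glycol cleavage of the terminal 1,2-diol gives the α-acyloxy aldehyde in one step without touching the ester.

Step 10
Reactants: 15 2-oxoethyl hexadecanoate
Product: 16 (Z)-2-(tert-butyldimethylsilyloxy)ethenyl hexadecanoate
Conditions: TBSOTf, Et3N, CH2Cl2, 0 °C
Reagents that add atoms: tert-butyldimethylsilyl trifluoromethanesulfonate, CC(C)(C)[Si](C)(C)OS(=O)(=O)C(F)(F)F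
Why: Soft enolisation (silyl triflate and amine) acts on the aldehyde, which is far easier to activate than the ester, and should give mainly the (Z)-enol silane, whose geometry does not matter later.

Step 11
Reactants: 13 (2S)-5-methoxy-2-methyl-2-[(E)-4-methyl-4-(trimethylsilyloxy)pent-2-en-1-yl]-8-(trimethylsilyl)chroman-7-yl trifluoromethanesulfonate; 16 (Z)-2-(tert-butyldimethylsilyloxy)ethenyl hexadecanoate
Product: 20 {(2S)-8-formyl-2-[(E)-4-hydroxy-4-methylpent-2-en-1-yl]-5-methoxy-2-methylchroman-7-yl}methyl hexadecanoate, via chromanyne 17 (not isolated), via silyloxybenzocyclobutene 18 (not isolated), via o-quinodimethane enol 19 (not isolated)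
Conditions: 16 (2.5 equiv), CsF (4 equiv), MeCN–PhMe 1:1, 23 °C; then Bu4NF·3H2O, THF, 0 °C
Reagents that add atoms: none
Why: Proposed new method: fluoride strips the C8 silyl group of 13 and triflate leaves C7 to give the 7,8-chromanyne 17, whose triple bond is flanked on the C8 side by C8a with the σ-withdrawing ring oxygen O1 and on the C7 side only by C6–H, so that, as in every 3-alkoxyaryne, C7 is the terminus with the larger internal angle and takes the nucleophile while negative charge builds up on C8 next to C8a–O1. The acyloxy-bearing carbon of 16 is the β-carbon of the silyl enol ether and hence its nucleophilic end, so it bonds to C7, the C8 carbanion collapses on the silyloxocarbenium carbon (4-exo-trig closure of ring C) to give 18, Bu4NF then frees the alkoxide, which opens by oxyanion-accelerated conrotatory 4π electrocyclic reaction to the o-quinodimethane 19, and proton transfer from water to the acyloxy-bearing terminus restores ring A with CH2OC(O)C15H31 on C7 and CHO on C8. The closest known reaction types are the regioselective [2+2] annulation of 3-alkoxyarynes with ketene silyl acetals or aldehyde enolates to benzocyclobutenol derivatives, the acyl-alkylation of arynes by β-keto esters (formal insertion into a C–C σ bond through the same kind of benzocyclobutenoxide) and the base-induced opening of benzocyclobutenols to o-alkylbenzaldehydes, and what is new is the α-acyloxy aldehyde enol silane as partner, which delivers formyl and acyloxymethyl together. The only ring closed is the four-membered ring C, which is opened again in the same flask, its two stereocentres are not controlled and are erased, no stereocentre is created in 20, and C2 is safe because no enolisable β-aryloxy ketone exists at this stage. Regioselectivity is needed twice, in the addition (secured by O1 beside C8 and by the polarity of 16) and against a 1,2-acyl shift in a cis-alkoxide, where the shifted isomer would have to open to a dienolate that places charge on the oxygen-bearing C8a and C5 whereas the wanted one spreads it over C8, C6 and C4a only, so the productive channel should drain any equilibrium. Chemoselectivity rests on the excess of the electron-rich alkene 16 over the unactivated, geometrically remote side-chain alkene.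

Step 12
Reactants: 20 {(2S)-8-formyl-2-[(E)-4-hydroxy-4-methylpent-2-en-1-yl]-5-methoxy-2-methylchroman-7-yl}methyl hexadecanoate
Product: 21 {(2S)-8-formyl-5-methoxy-2-methyl-2-(4-methyl-2-oxopent-3-en-1-yl)chroman-7-yl}methyl hexadecanoate (target)
Conditions: [C5H5NH][CrO3Cl] (pyridinium chlorochromate), 4 Å molecular sieves, CH2Cl2, 23 °C
Reagents that add atoms: pyridinium chlorochromate (supplies the ketone oxygen), [O-][Cr](=O)(=O)Cl.c1cc[nH+]cc1
Why: In the Babler–Dauben oxidative transposition the chromate ester of the tertiary allylic alcohol undergoes a [3,3] shift to the secondary allylic chromate, which collapses to the enone, and the non-basic medium gives the new β-aryloxy ketone no chance of retro-oxa-Michael opening, so C2 stays (S).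

Compound list
1 | 2,4-dihydroxy-6-methoxybenzaldehyde | COc1cc(O)cc(O)c1C=O | starting material
2 | 2,4-bis(tert-butoxycarbonyloxy)-6-methoxybenzaldehyde | COc1cc(OC(=O)OC(C)(C)C)cc(OC(=O)OC(C)(C)C)c1C=O | intermediate
3 | [2,4-bis(tert-butoxycarbonyloxy)-6-methoxyphenyl]methanol | COc1cc(OC(=O)OC(C)(C)C)cc(OC(=O)OC(C)(C)C)c1CO | intermediate
4 | 2-methylallylmagnesium chloride | CC(=C)C[Mg]Cl | starting material
5 | 3-(tert-butoxycarbonyloxy)-5-methoxy-6-methylidenecyclohexa-2,4-dien-1-one (o-quinone methide, not isolated) | C=C1C(=O)C=C(OC(=O)OC(C)(C)C)C=C1OC | intermediate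
6 | tert-butyl 3-hydroxy-5-methoxy-4-(3-methylbut-3-en-1-yl)phenyl carbonate | COc1cc(OC(=O)OC(C)(C)C)cc(O)c1CCC(C)=C | intermediate
7 | methyl acrylate | C=CC(=O)OC | starting material
8 | methyl (E)-4-[(2S)-7-(tert-butoxycarbonyloxy)-5-methoxy-2-methylchroman-2-yl]but-2-enoate | CC(C)(C)OC(=O)Oc1cc(OC)c2c(c1)O[C@](C)(C/C=C/C(=O)OC)CC2 | intermediate
9 | (2S)-2-[(E)-4-hydroxy-4-methylpent-2-en-1-yl]-5-methoxy-2-methylchroman-7-ol | Oc1cc(OC)c2c(c1)O[C@](C)(C/C=C/C(C)(C)O)CC2 | intermediate
10 | (2S)-8-bromo-2-[(E)-4-hydroxy-4-methylpent-2-en-1-yl]-5-methoxy-2-methylchroman-7-ol | Oc1cc(OC)c2c(c1Br)O[C@](C)(C/C=C/C(C)(C)O)CC2 | intermediate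
11 | (2S)-8-bromo-5-methoxy-2-methyl-2-[(E)-4-methyl-4-(trimethylsilyloxy)pent-2-en-1-yl]-7-(trimethylsilyloxy)chroman | C[Si](C)(C)Oc1cc(OC)c2c(c1Br)O[C@](C)(C/C=C/C(C)(C)O[Si](C)(C)C)CC2 | intermediate
12 | lithium (2S)-5-methoxy-2-methyl-2-[(E)-4-methyl-4-(trimethylsilyloxy)pent-2-en-1-yl]-8-(trimethylsilyl)chroman-7-olate (not isolated) | [Li+].[O-]c1cc(OC)c2c(c1[Si](C)(C)C)O[C@](C)(C/C=C/C(C)(C)O[Si](C)(C)C)CC2 | intermediate
13 | (2S)-5-methoxy-2-methyl-2-[(E)-4-methyl-4-(trimethylsilyloxy)pent-2-en-1-yl]-8-(trimethylsilyl)chroman-7-yl trifluoromethanesulfonate | O=S(=O)(Oc1cc(OC)c2c(c1[Si](C)(C)C)O[C@](C)(C/C=C/C(C)(C)O[Si](C)(C)C)CC2)C(F)(F)F | intermediate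
14 | rac-1-monopalmitin (2,3-dihydroxypropyl hexadecanoate) | CCCCCCCCCCCCCCCC(=O)OCC(O)CO | starting material
15 | 2-oxoethyl hexadecanoate | CCCCCCCCCCCCCCCC(=O)OCC=O | intermediate
16 | (Z)-2-(tert-butyldimethylsilyloxy)ethenyl hexadecanoate | CCCCCCCCCCCCCCCC(=O)O/C=C\O[Si](C)(C)C(C)(C)C | intermediate
17 | (2S)-7,8-didehydro-5-methoxy-2-methyl-2-[(E)-4-methyl-4-(trimethylsilyloxy)pent-2-en-1-yl]chroman (aryne, not isolated) | C1=C(OC)C2=C(C#C1)O[C@](C)(C/C=C/C(C)(C)O[Si](C)(C)C)CC2 | intermediate
18 | cyclobutene-fused chroman with CH(OC(O)C15H31) on C7 and CH(OSiMe2tBu) on C8, (2S), both ring C centres uncontrolled (not isolated) | CCCCCCCCCCCCCCCC(=O)OC1C(O[Si](C)(C)C(C)(C)C)c2c1cc(OC)c1c2O[C@](C)(C/C=C/C(C)(C)O[Si](C)(C)C)CC1 | intermediate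
19 | o-quinodimethane enol with C7=CH–OC(O)C15H31 and C8=CH–OH, (2S) (not isolated) | CCCCCCCCCCCCCCCC(=O)OC=C1C=C(OC)C2=C(C1=CO)O[C@](C)(C/C=C/C(C)(C)O)CC2 | intermediate
20 | {(2S)-8-formyl-2-[(E)-4-hydroxy-4-methylpent-2-en-1-yl]-5-methoxy-2-methylchroman-7-yl}methyl hexadecanoate | CCCCCCCCCCCCCCCC(=O)OCc1cc(OC)c2c(c1C=O)O[C@](C)(C/C=C/C(C)(C)O)CC2 | intermediate
21 | {(2S)-8-formyl-5-methoxy-2-methyl-2-(4-methyl-2-oxopent-3-en-1-yl)chroman-7-yl}methyl hexadecanoate | CCCCCCCCCCCCCCCC(=O)OCc1cc(OC)c2c(c1C=O)O[C@](C)(CC(=O)C=C(C)C)CC2 | target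

Total step count: 12. Longest linear sequence: 10 (steps 1–8, 11, 12).

Steps most likely to fail

**Step 11.** Three processes could go wrong.
- Fluoride may desilylate the enol silane faster than it releases the aryne. The free enolate would then be lost by acyl shift and self-condensation.
- The C8 carbanion may be protonated before ring C closes.
- Acyl migration may outrun ring opening.

The fallback uses known chemistry without an aryne. It sets out from 9 and returns at 20.
- Magnesium-phenolate-directed ortho-formylation (Casnati–Skattebøl; MgCl2, Et3N, paraformaldehyde, MeCN, reflux) should give (2S)-7-hydroxy-2-[(E)-4-hydroxy-4-methylpent-2-en-1-yl]-5-methoxy-2-methylchroman-8-carbaldehyde F1.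
- PhNTf2 with K2CO3 triflates only the phenol and gives (2S)-8-formyl-2-[(E)-4-hydroxy-4-methylpent-2-en-1-yl]-5-methoxy-2-methylchroman-7-yl trifluoromethanesulfonate F2.
- A Migita–Kosugi–Stille hydroxymethylation with Bu3SnCH2OH (Pd(PPh3)4, LiCl, dioxane, 90 °C) makes the same C7–CH2 bond and gives (2S)-2-[(E)-4-hydroxy-4-methylpent-2-en-1-yl]-7-(hydroxymethyl)-5-methoxy-2-methylchroman-8-carbaldehyde F3.
- Palmitoyl chloride in pyridine at 0 °C acylates the primary alcohol in preference to the tertiary one and gives 20.

**Step 6.** Site selectivity between C6 and C8 may be poor, and a second bromination may occur. The fallback replaces electrophilic substitution by directed ortho-metalation, where coordination and not ring nucleophilicity decides. It sets out from 9 and returns at 13.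
- ClC(O)NEt2 with K2CO3 in MeCN carbamoylates the phenol to (2S)-2-[(E)-4-hydroxy-4-methylpent-2-en-1-yl]-5-methoxy-2-methylchroman-7-yl N,N-diethylcarbamate F4.
- sBuLi (2.2 equiv) with TMEDA at −78 °C deprotonates the alcohol and then C8, which lies between the carbamate and the exposed in-plane lone pair of O1.
- Me3SiCl then silylates carbon and oxygen together to give (2S)-5-methoxy-2-methyl-2-[(E)-4-methyl-4-(trimethylsilyloxy)pent-2-en-1-yl]-8-(trimethylsilyl)chroman-7-yl N,N-diethylcarbamate F5.
- LiAlH4 in THF at 0 °C cleaves the carbamate reductively to (2S)-5-methoxy-2-methyl-2-[(E)-4-methyl-4-(trimethylsilyloxy)pent-2-en-1-yl]-8-(trimethylsilyl)chroman-7-ol F6.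
- PhNTf2 with Et3N converts F6 into 13.

**Step 12.** Ionisation and dehydration of the tertiary allylic alcohol may compete with the [3,3] shift, which also has to move toward a carbon next to a neopentyl position. The fallback separates rearrangement from oxidation and avoids acidic hexavalent chromium. It sets out from 20 and returns at 21.
- Catalytic Ph3SiOReO3 in Et2O at 0 °C equilibrates the allylic alcohol by 1,3-transposition toward the isomer with the trisubstituted alkene. This isomer is {(2S)-8-formyl-2-(2-hydroxy-4-methylpent-3-en-1-yl)-5-methoxy-2-methylchroman-7-yl}methyl hexadecanoate F7, as both carbinol epimers.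
- MnO2 in CH2Cl2 oxidises F7 to 21.

Further compounds
F1 | step 11 | (2S)-7-hydroxy-2-[(E)-4-hydroxy-4-methylpent-2-en-1-yl]-5-methoxy-2-methylchroman-8-carbaldehyde | Oc1cc(OC)c2c(c1C=O)O[C@](C)(C/C=C/C(C)(C)O)CC2
F2 | step 11 | (2S)-8-formyl-2-[(E)-4-hydroxy-4-methylpent-2-en-1-yl]-5-methoxy-2-methylchroman-7-yl trifluoromethanesulfonate | O=S(=O)(Oc1cc(OC)c2c(c1C=O)O[C@](C)(C/C=C/C(C)(C)O)CC2)C(F)(F)F
F3 | step 11 | (2S)-2-[(E)-4-hydroxy-4-methylpent-2-en-1-yl]-7-(hydroxymethyl)-5-methoxy-2-methylchroman-8-carbaldehyde | OCc1cc(OC)c2c(c1C=O)O[C@](C)(C/C=C/C(C)(C)O)CC2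
F4 | step 6 | (2S)-2-[(E)-4-hydroxy-4-methylpent-2-en-1-yl]-5-methoxy-2-methylchroman-7-yl N,N-diethylcarbamate | CCN(CC)C(=O)Oc1cc(OC)c2c(c1)O[C@](C)(C/C=C/C(C)(C)O)CC2
F5 | step 6 | (2S)-5-methoxy-2-methyl-2-[(E)-4-methyl-4-(trimethylsilyloxy)pent-2-en-1-yl]-8-(trimethylsilyl)chroman-7-yl N,N-diethylcarbamate | CCN(CC)C(=O)Oc1cc(OC)c2c(c1[Si](C)(C)C)O[C@](C)(C/C=C/C(C)(C)O[Si](C)(C)C)CC2
F6 | step 6 | (2S)-5-methoxy-2-methyl-2-[(E)-4-methyl-4-(trimethylsilyloxy)pent-2-en-1-yl]-8-(trimethylsilyl)chroman-7-ol | Oc1cc(OC)c2c(c1[Si](C)(C)C)O[C@](C)(C/C=C/C(C)(C)O[Si](C)(C)C)CC2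
F7 | step 12 | {(2S)-8-formyl-2-(2-hydroxy-4-methylpent-3-en-1-yl)-5-methoxy-2-methylchroman-7-yl}methyl hexadecanoate (both carbinol epimers) | CCCCCCCCCCCCCCCC(=O)OCc1cc(OC)c2c(c1C=O)O[C@](C)(CC(O)C=C(C)C)CC2
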